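- Of the 3 questions, the low end could be bracketed by hand: elm holds the most starting material per partner, so I put it last.

| flask | starting material | partner | free catalyst | remark | time |
|---|---|---|---|---|---|
| teal | 0.44 M | 1 M | 2 mM | run made earlier |  |
| alder | 1.2 M | 2.00 M | 6.0 mM |  | 20 h |
| elm | 1.5 M | 0.600 M | 6.0 mM |  | 20 h |
| maple | 0.40 M | 1.00 M | 2.0 mM |  | 20 h |
| birch | 0.20 M | 1.00 M | 0.60 mM |  | 20 h |
| oak | 1.5 M | 1.00 M | 2.0 mM |  | 20 h |

teal run (percent of the starting material charged)

| time / h | target / % | side product / % |
|---|---|---|
| 0.833 | 5.9 | 1.5 |
| 2.50 | 12.2 | 7.4 |
| 5.00 | 21.7 | 20.7 |
| 8.00 | 26.0 | 38.4 |

(each reading ± 1 percentage point)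

- a species is counted by the starting material in it: one side product counts as two
- no earlier run changes the charge of free catalyst; that part of a forecast is a guess

* ranking by share of target in all that became target or side product or isomer of the product, from high to low, at 20 h (alder / elm / maple / birch / oak)
* the share of target in all that became target or side product or isomer of the product of the flask you put first, at 20 h
* the share of target in all that became target or side product or isomer of the product of the flask you put last, at 20 h

- I assumed that each target takes one partner and that each side product takes one target and one further starting material. Partner is then elm's limiting reagent, and its balance gives the conversion ceiling, twice the partner charged over the starting material charged, 80.0% in elm, which leaves [starting material] a floor of 0.300 M.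
- In teal, partner spent (target plus half the side product) ran at 0.0351 M h⁻¹ early and averaged 0.0249 M h⁻¹ up to the last reading. The last two readings give 0.603 L mol⁻¹ h⁻¹ for starting material + target.
- Upper bound: suppose extra catalyst adds nothing. Elm then spends 0.497 M of partner, [starting material] ends near 0.506 M, and target sits where making balances loss, near 0.0815 M. Its share is 8.20%.
- Lower bound: suppose the pace scales with catalyst, by 3.00. The 0.600 M of partner then lasts 8.05 h, and that same target level decays for the remaining time against the floor, giving 0.781% at the ceiling.
- The forecast gave birch > maple > alder > oak > elm, with 48% first and 1.5% last, on the ground that “Excess starting material destroys target”.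
- The flasks gave birch > maple > alder > oak > elm, from 38.4% down to 2.02%, which lies above my lower bound and below my upper one.

    starting material + target → side product (k = 0.570 L mol⁻¹ h⁻¹)
    catalyst intermediate B → by-product + catalyst intermediate C (k = 140 h⁻¹)
    catalyst intermediate C → free catalyst + target (k = 65.0 h⁻¹)
    target + free catalyst ⇌ isomer of the product + free catalyst, rate k4*[free catalyst]*[target] forward; the back reaction follows from the equilibrium constant (K = 2.90, k = 8.80 L mol⁻¹ h⁻¹)
    starting material + free catalyst ⇌ catalyst intermediate A (K = 33.0 L mol⁻¹, k = 120 L mol⁻¹ h⁻¹)
    partner + catalyst intermediate A → catalyst intermediate B (k = 55.0 L mol⁻¹ h⁻¹)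

- In elm, the binding of starting material to free catalyst had 90% of its turnover up to 20 h behind it by 10.0 h. At 20.0 h, catalyst intermediate A held 90.9% of the catalyst, partner stood at 0.543% of its charge and side product at 75.5%. Conversion was 77.9% against the ceiling of 80.0%, and at 200 h the starting material stood at 20.0%, the 20.0% the ceiling leaves. With 2.4 M of partner on the same charge, partner is no longer the limiting reagent and the ceiling is 100%: there starting material ran out first, with 0% left and partner at 59% of its charge.

The runs were computed for substances that don't exist.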